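Rings A and B are unfolded into an (E,E)-farnesyl chain on the arene CH2, with the terminal (E)-methyl oxidised so that it becomes the equatorial C4 carboxyl. One titanocene-mediated radical bicyclisation of the terminal epoxide forms the C4–C5 and C10–C9 bonds, closes both six-membered rings, sets C4, C5, C9 and C10 from the epoxide carbon C3, and leaves C8 as the exocyclic methylene. The feature exploited is that C1–C10, the C11 link, both ring methyls and the C8 methylene coincide with the farnesyl skeleton. The precursor, an epoxyfarnesyl trimethoxynaphthalene with a silyloxymethyl terminus, is assembled from an aryl bromide and an epoxy allylic bromide.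

Key step: step 12

Remark: the decalin is numbered as in the labdane terpenoids (C1–C10, C11 = CH2 link to the arene, C12 = exocyclic CH2); the naphthalene is numbered so that C8 carries the link and C1 is its peri neighbour. The supplied precursor and product structures were checked for mutual consistency (E,E geometry, (R,R)-epoxide from the D-tartrate, C3–C10 configurations) and are used unchanged as 17 and 19.

Step 1
Reactants: 1 2,6-dimethylnaphthalene
Product: 2 1-bromo-2,6-dimethylnaphthalene
Conditions: Br2 (1.05 equiv), CH2Cl2, 0 °C to rt, dark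
Reagents that add atoms: bromine, BrBr
Why: Electrophilic aromatic bromination goes to the α-position ortho to a methyl group, and since C1 and C5 are symmetry-equivalent only one monobromide can form.

Step 2
Reactants: 2 1-bromo-2,6-dimethylnaphthalene
Product: 3 5-bromo-2,6-dimethylnaphthalene-1,4-dione
Conditions: H5IO6 (4 equiv), CrO3 (10 mol%), MeCN, 5 °C to rt
Reagents that add atoms: periodic acid, O=I(O)(O)(O)(O)O
Why: Oxidation of a naphthalene to its para-quinone by catalytic hexavalent chromium with periodic acid takes place on the methyl-bearing ring, because the other ring is deactivated and blocked at C1 by bromine, which puts one carbonyl peri to bromine with the quinone C–H next to it.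

Step 3
Reactants: 3 5-bromo-2,6-dimethylnaphthalene-1,4-dione
Product: 4 5-bromo-2,3-epoxy-2,6-dimethyl-2,3-dihydronaphthalene-1,4-dione (racemic)
Conditions: 30% aq. H2O2, Na2CO3 (cat.), EtOH/H2O, 0 °C to rt
Reagents that add atoms: hydrogen peroxide, OO
Why: Weitz–Scheffer nucleophilic epoxidation of the electron-poor quinone double bond by hydroperoxide anion gives the racemic cis-fused epoxide, whose two stereocentres disappear in the next step.

Step 4
Reactants: 4 5-bromo-2,3-epoxy-2,6-dimethyl-2,3-dihydronaphthalene-1,4-dione (racemic)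
Product: 5 8-bromo-2-hydroxy-3,7-dimethylnaphthalene-1,4-dione
Conditions: conc. H2SO4, rt, 15 min; then ice-water
Reagents that add atoms: none
Why: Acid-promoted opening of the quinone epoxide followed by enolisation (the isomerisation known for menadione oxide) leaves the oxygen on the former C–H carbon, that is, next to the carbonyl peri to bromine.

Step 5
Reactants: 5 8-bromo-2-hydroxy-3,7-dimethylnaphthalene-1,4-dione
Product: 7 8-bromo-1,2,4-trimethoxy-3,7-dimethylnaphthalene, via naphthalenetriol 6 (not isolated)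
Conditions: Na2S2O4, THF/H2O, rt; then aq. KOH, Me2SO4, Bu4NBr (cat.), rt, under N2
Reagents that add atoms: dimethyl sulfate, COS(=O)(=O)OC
Why: Reductive methylation, in which dithionite reduces the quinone to the triol and Williamson O-methylation caps all three phenoxides before air can reoxidise them.

Step 6
Reactants: 8 (2E,6E)-farnesyl acetate
Product: 9 (2E,6E,10E)-12-hydroxyfarnesyl acetate
Conditions: SeO2 (0.3 equiv), salicylic acid (0.1 equiv), t-BuOOH (70% aq.), CH2Cl2, rt
Reagents that add atoms: tert-butyl hydroperoxide, CC(C)(C)OO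
Why: Riley allylic oxidation with catalytic SeO2 (ene reaction then 2,3-sigmatropic shift) attacks the most accessible terminal trisubstituted alkene at its (E)-methyl group and gives the (E)-allylic alcohol, the alkene next to the acetate being deactivated.

Step 7
Reactants: 9 (2E,6E,10E)-12-hydroxyfarnesyl acetate
Product: 10 (2E,6E)-9-[(2R,3R)-3-(hydroxymethyl)-3-methyloxiran-2-yl]-3,7-dimethylnona-2,6-dien-1-yl acetate
Conditions: Ti(OiPr)4 (10 mol%), diethyl D-(−)-tartrate (12 mol%), t-BuOOH (anhydrous), 4 Å MS, CH2Cl2, −20 °C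
Reagents that add atoms: tert-butyl hydroperoxide, CC(C)(C)OO
Why: Katsuki–Sharpless asymmetric epoxidation touches only the allylic-alcohol alkene, and the D-tartrate ligand delivers oxygen to the face that gives the (R,R)-epoxide, trans because the alkene is E.

Step 8
Reactants: 10 (2E,6E)-9-[(2R,3R)-3-(hydroxymethyl)-3-methyloxiran-2-yl]-3,7-dimethylnona-2,6-dien-1-yl acetate
Product: 11 (2E,6E)-9-[(2R,3R)-3-[(tert-butyldimethylsilyl)oxymethyl]-3-methyloxiran-2-yl]-3,7-dimethylnona-2,6-dien-1-yl acetate
Conditions: TBSCl, imidazole, DMF, 0 °C to rt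
Reagents that add atoms: tert-butyldimethylsilyl chloride, CC(C)(C)[Si](C)(C)Cl
Why: Imidazole-promoted silylation of the primary alcohol, to which the epoxide and the acetate are inert.

Step 9
Reactants: 11 (2E,6E)-9-[(2R,3R)-3-[(tert-butyldimethylsilyl)oxymethyl]-3-methyloxiran-2-yl]-3,7-dimethylnona-2,6-dien-1-yl acetate
Product: 12 (2E,6E)-9-[(2R,3R)-3-[(tert-butyldimethylsilyl)oxymethyl]-3-methyloxiran-2-yl]-3,7-dimethylnona-2,6-dien-1-ol
Conditions: K2CO3 (0.2 equiv), MeOH, 0 °C to rt
Reagents that add atoms: none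
Why: Base-catalysed transesterification (methanolysis) removes the acetate without touching the silyl ether or the fully substituted epoxide.

Step 10
Reactants: 12 (2E,6E)-9-[(2R,3R)-3-[(tert-butyldimethylsilyl)oxymethyl]-3-methyloxiran-2-yl]-3,7-dimethylnona-2,6-dien-1-ol
Product: 14 (2E,6E)-1-bromo-9-[(2R,3R)-3-[(tert-butyldimethylsilyl)oxymethyl]-3-methyloxiran-2-yl]-3,7-dimethylnona-2,6-diene, via mesylate 13 (not isolated)
Conditions: MsCl, Et3N, THF, −40 °C; then LiBr, THF, −40 to 0 °C; used crude
Reagents that add atoms: lithium bromide, [Li+].[Br-]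
Why: Mesylation then SN2 displacement by bromide (Finkelstein type) at low temperature, the standard conversion of epoxy-polyprenols into their allylic bromides, keeps the (E)-alkene and the epoxide intact.

Step 11
Reactants: 7 8-bromo-1,2,4-trimethoxy-3,7-dimethylnaphthalene; 14 (2E,6E)-1-bromo-9-[(2R,3R)-3-[(tert-butyldimethylsilyl)oxymethyl]-3-methyloxiran-2-yl]-3,7-dimethylnona-2,6-diene
Product: 17 8-[(2E,6E)-9-[(2R,3R)-3-[(tert-butyldimethylsilyl)oxymethyl]-3-methyloxiran-2-yl]-3,7-dimethylnona-2,6-dien-1-yl]-1,2,4-trimethoxy-3,7-dimethylnaphthalene, via aryllithium 15 (not isolated), via arylcopper 16 (not isolated)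
Conditions: 7, t-BuLi (2 equiv), THF, −78 °C; CuBr·SMe2 (1 equiv), −78 to −40 °C; then 14, −78 to 0 °C
Reagents that add atoms: none
Why: Bromine–lithium exchange, transmetalation to the arylcopper and SN2 substitution of the primary allylic bromide (copper-mediated aryl–allyl coupling) join the fragments at the unsubstituted α-carbon with retention of alkene geometry, while the trisubstituted epoxide and the silyl ether do not react at low temperature.

Step 12
Reactants: 17 8-[(2E,6E)-9-[(2R,3R)-3-[(tert-butyldimethylsilyl)oxymethyl]-3-methyloxiran-2-yl]-3,7-dimethylnona-2,6-dien-1-yl]-1,2,4-trimethoxy-3,7-dimethylnaphthalene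
Product: 19 8-[[(3R,4S,5S,9R,10S)-4-[(tert-butyldimethylsilyl)oxymethyl]-3-hydroxy-4,10-dimethyl-8-methylidenedecalin-9-yl]methyl]-1,2,4-trimethoxy-3,7-dimethylnaphthalene, via titanium alkoxide 18 (not isolated)
Conditions: Cp2TiCl2 (2.5 equiv), Mn dust (8 equiv), degassed THF, rt, slow addition of 17; then aq. NaH2PO4
Reagents that add atoms: none
Why: The trivalent titanium reagent Cp2TiCl, generated from Cp2TiCl2 by Mn, gives one electron to the epoxide, whose more substituted C–O bond breaks to leave a tertiary C4 radical and a titanium-bound oxygen on C3; this radical adds to C5, the new tertiary C10 radical adds to C9, and the tertiary C8 radical is taken up by a second Cp2TiCl and loses a hydrogen from its methyl group, which leaves the C8 exocyclic methylene. The closest known reaction type is the titanocene-mediated radical cyclisation of epoxypolyprenes, including aryl-bearing and terminally oxygenated ones, that ends in exocyclic alkenes. Ring A closes by a 6-endo-trig addition (C4 to C5) and ring B by a second 6-endo-trig addition (C10 to C9), both through a chair–chair folding of the chain. C3 keeps the configuration of the epoxide carbon because its C–O bond is never broken; the trans fusion at C5/C10 and the equatorial arylmethyl group at C9 follow from the two (E)-alkenes in the chair–chair array anchored by the equatorial titanoxy group; C4 is set when the planar radical places its larger CH2OSi arm equatorial, away from the axial C10 methyl. The step needs opening toward the tertiary radical, 6-endo closure in preference to 5-exo, alkene formation in place of reduction and an untouched arene; the substitution pattern of epoxide and alkenes sends each radical to the less substituted carbon, and conditions free of Lewis acid spare the silyl ether and the electron-rich naphthalene, whose positions flanking the CH2 link are both substituted. The C4 outcome is the least certain element, and a minor C4 epimer would be removed by chromatography at this stage.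

Step 13
Reactants: 19 8-[[(3R,4S,5S,9R,10S)-4-[(tert-butyldimethylsilyl)oxymethyl]-3-hydroxy-4,10-dimethyl-8-methylidenedecalin-9-yl]methyl]-1,2,4-trimethoxy-3,7-dimethylnaphthalene
Product: 20 O-[(3R,4S,5S,9R,10S)-decalin-3-yl] imidazole-1-carbothioate of 19
Conditions: 1,1'-thiocarbonyldiimidazole (3 equiv), DMAP (0.5 equiv), ClCH2CH2Cl, 80 °C
Reagents that add atoms: 1,1'-thiocarbonyldiimidazole, S=C(n1ccnc1)n1ccnc1
Why: Thioacylation of the secondary C3 alcohol, the first stage of a Barton–McCombie deoxygenation, under neutral conditions that leave the silyl ether in place.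

Step 14
Reactants: 20 O-[(3R,4S,5S,9R,10S)-decalin-3-yl] imidazole-1-carbothioate of 19
Product: 21 8-[[(4S,5S,9R,10S)-4-[(tert-butyldimethylsilyl)oxymethyl]-4,10-dimethyl-8-methylidenedecalin-9-yl]methyl]-1,2,4-trimethoxy-3,7-dimethylnaphthalene
Conditions: Bu3SnH (3 equiv), AIBN (0.2 equiv), toluene, 100 °C
Reagents that add atoms: none
Why: Barton–McCombie radical deoxygenation, in which the stannyl radical adds to C=S, the C3–O bond fragments and the secondary C3 radical is reduced by the stannane; C3 becomes CH2 and the remote alkene is not involved.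

Step 15
Reactants: 21 8-[[(4S,5S,9R,10S)-4-[(tert-butyldimethylsilyl)oxymethyl]-4,10-dimethyl-8-methylidenedecalin-9-yl]methyl]-1,2,4-trimethoxy-3,7-dimethylnaphthalene
Product: 22 [(4S,5S,9R,10S)-4,10-dimethyl-8-methylidene-9-[(1,2,4-trimethoxy-3,7-dimethylnaphthalen-8-yl)methyl]decalin-4-yl]methanol
Conditions: Bu4NF (1 M in THF), THF, rt to 45 °C
Reagents that add atoms: none
Why: Fluoride-mediated desilylation of the neopentyl silyl ether, to which no other group in the molecule responds.

Step 16
Reactants: 22 [(4S,5S,9R,10S)-4,10-dimethyl-8-methylidene-9-[(1,2,4-trimethoxy-3,7-dimethylnaphthalen-8-yl)methyl]decalin-4-yl]methanol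
Product: 24 (4S,5S,9R,10S)-4,10-dimethyl-8-methylidene-9-[(1,2,4-trimethoxy-3,7-dimethylnaphthalen-8-yl)methyl]decalin-4-carboxylic acid, via aldehyde 23 (not isolated)
Conditions: Dess–Martin periodinane, NaHCO3, CH2Cl2, rt; then NaClO2, NaH2PO4, 2-methyl-2-butene, t-BuOH/H2O, rt
Reagents that add atoms: sodium chlorite, [Na+].[O-]Cl=O
Why: Dess–Martin oxidation to the non-enolisable neopentyl aldehyde then Pinnick chlorite oxidation gives the acid, with 2-methyl-2-butene consuming HOCl so that the exocyclic alkene and the electron-rich arene are spared.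

Step 17
Reactants: 24 (4S,5S,9R,10S)-4,10-dimethyl-8-methylidene-9-[(1,2,4-trimethoxy-3,7-dimethylnaphthalen-8-yl)methyl]decalin-4-carboxylic acid
Product: 25 (4S,5S,9R,10S)-9-[(2-methoxy-3,7-dimethyl-1,4-dioxo-1,4-dihydronaphthalen-8-yl)methyl]-4,10-dimethyl-8-methylidenedecalin-4-carboxylic acid
Conditions: (NH4)2Ce(NO3)6 (2.5 equiv), MeCN/H2O, 0 °C
Reagents that add atoms: water, O
Why: Oxidative demethylation of the para-related C1 and C4 methoxy groups by tetravalent cerium gives the 2-methoxy-1,4-naphthoquinone, and any ortho-quinone isomer converges on the same compound in the last step.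

Step 18
Reactants: 25 (4S,5S,9R,10S)-9-[(2-methoxy-3,7-dimethyl-1,4-dioxo-1,4-dihydronaphthalen-8-yl)methyl]-4,10-dimethyl-8-methylidenedecalin-4-carboxylic acid
Product: 26 (4S,5S,9R,10S)-9-[(2-hydroxy-3,7-dimethyl-1,4-dioxo-1,4-dihydronaphthalen-8-yl)methyl]-4,10-dimethyl-8-methylidenedecalin-4-carboxylic acid (CNP0259461.3)
Conditions: 1 M aq. NaOH, MeOH/THF, rt; then 1 M HCl to pH 3
Reagents that add atoms: sodium hydroxide, [Na+].[OH-]
Why: Addition–elimination hydrolysis of the vinylogous methyl ester (2-methoxy- to 2-hydroxy-1,4-naphthoquinone) by hydroxide, then acidification; no stereocentre is epimerisable under these conditions.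

Compound list
1 | 2,6-dimethylnaphthalene | Cc1ccc2cc(C)ccc2c1 | starting material
2 | 1-bromo-2,6-dimethylnaphthalene | Cc1ccc2c(Br)c(C)ccc2c1 | intermediate
3 | 5-bromo-2,6-dimethylnaphthalene-1,4-dione (C4 carbonyl peri to Br, quinone C3–H) | CC1=CC(=O)c2c(Br)c(C)ccc2C1=O | intermediate
4 | 5-bromo-2,3-epoxy-2,6-dimethyl-2,3-dihydronaphthalene-1,4-dione (racemic, cis-fused epoxide) | CC12OC1C(=O)c1c(Br)c(C)ccc1C2=O | intermediate
5 | 8-bromo-2-hydroxy-3,7-dimethylnaphthalene-1,4-dione | CC1=C(O)C(=O)c2c(Br)c(C)ccc2C1=O | intermediate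
6 | 8-bromo-3,7-dimethylnaphthalene-1,2,4-triol | Cc1c(O)c(O)c2c(Br)c(C)ccc2c1O | intermediate (not isolated)
7 | 8-bromo-1,2,4-trimethoxy-3,7-dimethylnaphthalene | COc1c(OC)c(C)c(OC)c2ccc(C)c(Br)c12 | intermediate
8 | (2E,6E)-farnesyl acetate | CC(C)=CCC/C(C)=C/CC/C(C)=C/COC(C)=O | starting material
9 | (2E,6E,10E)-12-hydroxyfarnesyl acetate | OC/C(C)=C/CC/C(C)=C/CC/C(C)=C/COC(C)=O | intermediate
10 | (2E,6E)-9-[(2R,3R)-3-(hydroxymethyl)-3-methyloxiran-2-yl]-3,7-dimethylnona-2,6-dien-1-yl acetate | CC(=O)OC/C=C(C)/CC/C=C(C)/CC[C@H]1O[C@]1(C)CO | intermediate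
11 | (2E,6E)-9-[(2R,3R)-3-[(tert-butyldimethylsilyl)oxymethyl]-3-methyloxiran-2-yl]-3,7-dimethylnona-2,6-dien-1-yl acetate | CC(=O)OC/C=C(C)/CC/C=C(C)/CC[C@H]1O[C@]1(C)CO[Si](C)(C)C(C)(C)C | intermediate
12 | (2E,6E)-9-[(2R,3R)-3-[(tert-butyldimethylsilyl)oxymethyl]-3-methyloxiran-2-yl]-3,7-dimethylnona-2,6-dien-1-ol | OC/C=C(C)/CC/C=C(C)/CC[C@H]1O[C@]1(C)CO[Si](C)(C)C(C)(C)C | intermediate
13 | methanesulfonate of 12 | CS(=O)(=O)OC/C=C(C)/CC/C=C(C)/CC[C@H]1O[C@]1(C)CO[Si](C)(C)C(C)(C)C | intermediate (not isolated)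
14 | (2E,6E)-1-bromo-9-[(2R,3R)-3-[(tert-butyldimethylsilyl)oxymethyl]-3-methyloxiran-2-yl]-3,7-dimethylnona-2,6-diene | BrC/C=C(C)/CC/C=C(C)/CC[C@H]1O[C@]1(C)CO[Si](C)(C)C(C)(C)C | intermediate
15 | (1,2,4-trimethoxy-3,7-dimethylnaphthalen-8-yl)lithium | [Li]c1c(C)ccc2c(OC)c(C)c(OC)c(OC)c12 | intermediate (not isolated)
16 | (1,2,4-trimethoxy-3,7-dimethylnaphthalen-8-yl)copper | [Cu]c1c(C)ccc2c(OC)c(C)c(OC)c(OC)c12 | intermediate (not isolated)
17 | 8-[(2E,6E)-9-[(2R,3R)-3-[(tert-butyldimethylsilyl)oxymethyl]-3-methyloxiran-2-yl]-3,7-dimethylnona-2,6-dien-1-yl]-1,2,4-trimethoxy-3,7-dimethylnaphthalene | COc1c(OC)c(C)c(OC)c2ccc(C)c(C/C=C(C)/CC/C=C(C)/CC[C@H]3O[C@]3(C)CO[Si](C)(C)C(C)(C)C)c12 | intermediate (precursor of the key step)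
18 | chlorotitanocene alkoxide of 19 (O3–TiCp2Cl) | C=C1CC[C@H]2[C@@](C)(CC[C@@H](O[Ti](Cl)(C3C=CC=C3)C3C=CC=C3)[C@]2(C)CO[Si](C)(C)C(C)(C)C)[C@@H]1Cc1c(C)ccc2c(OC)c(C)c(OC)c(OC)c12 | intermediate (not isolated)
19 | 8-[[(3R,4S,5S,9R,10S)-4-[(tert-butyldimethylsilyl)oxymethyl]-3-hydroxy-4,10-dimethyl-8-methylidenedecalin-9-yl]methyl]-1,2,4-trimethoxy-3,7-dimethylnaphthalene (trans-decalin; 3-OH, 4-CH2OSi and 9-CH2Ar equatorial; 4-CH3 and 10-CH3 axial on one face) | C=C1CC[C@H]2[C@@](C)(CC[C@@H](O)[C@]2(C)CO[Si](C)(C)C(C)(C)C)[C@@H]1Cc1c(C)ccc2c(OC)c(C)c(OC)c(OC)c12 | intermediate (product of the key step)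
20 | O-[(3R,4S,5S,9R,10S)-decalin-3-yl] imidazole-1-carbothioate of 19 | C=C1CC[C@H]2[C@@](C)(CC[C@@H](OC(=S)n3ccnc3)[C@]2(C)CO[Si](C)(C)C(C)(C)C)[C@@H]1Cc1c(C)ccc2c(OC)c(C)c(OC)c(OC)c12 | intermediate
21 | 8-[[(4S,5S,9R,10S)-4-[(tert-butyldimethylsilyl)oxymethyl]-4,10-dimethyl-8-methylidenedecalin-9-yl]methyl]-1,2,4-trimethoxy-3,7-dimethylnaphthalene | C=C1CC[C@H]2[C@@](C)(CCC[C@]2(C)CO[Si](C)(C)C(C)(C)C)[C@@H]1Cc1c(C)ccc2c(OC)c(C)c(OC)c(OC)c12 | intermediate
22 | [(4S,5S,9R,10S)-4,10-dimethyl-8-methylidene-9-[(1,2,4-trimethoxy-3,7-dimethylnaphthalen-8-yl)methyl]decalin-4-yl]methanol | C=C1CC[C@H]2[C@@](C)(CCC[C@]2(C)CO)[C@@H]1Cc1c(C)ccc2c(OC)c(C)c(OC)c(OC)c12 | intermediate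
23 | (4S,5S,9R,10S)-4,10-dimethyl-8-methylidene-9-[(1,2,4-trimethoxy-3,7-dimethylnaphthalen-8-yl)methyl]decalin-4-carbaldehyde | C=C1CC[C@H]2[C@@](C)(CCC[C@]2(C)C=O)[C@@H]1Cc1c(C)ccc2c(OC)c(C)c(OC)c(OC)c12 | intermediate (not isolated)
24 | (4S,5S,9R,10S)-4,10-dimethyl-8-methylidene-9-[(1,2,4-trimethoxy-3,7-dimethylnaphthalen-8-yl)methyl]decalin-4-carboxylic acid | C=C1CC[C@H]2[C@@](C)(CCC[C@]2(C)C(=O)O)[C@@H]1Cc1c(C)ccc2c(OC)c(C)c(OC)c(OC)c12 | intermediate
25 | (4S,5S,9R,10S)-9-[(2-methoxy-3,7-dimethyl-1,4-dioxo-1,4-dihydronaphthalen-8-yl)methyl]-4,10-dimethyl-8-methylidenedecalin-4-carboxylic acid | C=C1CC[C@H]2[C@@](C)(CCC[C@]2(C)C(=O)O)[C@@H]1Cc1c(C)ccc2c1C(=O)C(OC)=C(C)C2=O | intermediate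
26 | (4S,5S,9R,10S)-9-[(2-hydroxy-3,7-dimethyl-1,4-dioxo-1,4-dihydronaphthalen-8-yl)methyl]-4,10-dimethyl-8-methylidenedecalin-4-carboxylic acid; equatorial CO2H, trans-decalin, equatorial C9 arylmethyl | C=C1CC[C@H]2[C@@](C)(CCC[C@]2(C)C(=O)O)[C@@H]1Cc1c(C)ccc2c1C(=O)C(O)=C(C)C2=O | target

Total step count: 18 (arene branch steps 1–5, terpenoid branch steps 6–10, union step 11, key step 12, endgame steps 13–18).
Longest linear sequence: 13 steps (steps 1–5 or 6–10, then 11–18).

Steps most likely to fail

Step 12. The radical cascade may be intercepted at the arene-bearing end, either by hydrogen transfer from the doubly activated ArCH2 position or by stalling after ring A beside the bulky arylmethyl group, and discrimination between equatorial and axial placement of the CH2OSi arm at C4 may be incomplete. The fallback leaves the arene out of the cyclisation and joins the fragments afterwards; it does not change how C4 is set. It sets out from 11 and returns at 21. Cp2TiCl (Cp2TiCl2, Mn, THF) would close the same two rings on the arene-free chain, the substrate class on which this cascade is best established, to give the bicyclic hydroxy acetate F1. K2CO3 in MeOH would give the diol F2. TEMPO with PhI(OAc)2 would oxidise only the primary alcohol and give the hydroxy aldehyde F3. An excess of aryllithium 15 (from 7 and t-BuLi) would add to the aldehyde and give the benzylic diol F4 as a mixture of C11 epimers. NaH, CS2 and MeI would convert both hydroxyls into the bis(xanthate) F5. Bu3SnH with AIBN would then remove both oxygen functions in one Barton–McCombie operation and return the route at 21.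

Step 11. The functionalised allylic bromide 14 may decay (bromide-induced epoxide opening, allylic transposition, halogen–metal exchange) faster than the hindered arylcopper captures it. The fallback unites the fragments before the terminus is functionalised; it sets out from 7 and returns at 17. Arylcopper 16 would be alkylated with commercial (2E,6E)-farnesyl bromide, a robust electrophile that can be used in excess, to give the farnesyl naphthalene F6. SeO2 with t-BuOOH would oxidise the terminal (E)-methyl and give the allylic alcohol F7. Sharpless epoxidation with Ti(OiPr)4 and diethyl D-tartrate would give the epoxy alcohol F8. TBSCl with imidazole would return the route at 17.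

Step 2. Direct oxidation may be unselective: attack on the benzylic methyl groups, loss of bromine by ipso oxidation and ring cleavage may outrun quinone formation. The fallback installs the oxygen stepwise through a naphthol; it sets out from 2 and returns at 3. A second equivalent of Br2 would give the symmetric 1,5-dibromo-2,6-dimethylnaphthalene F9. Exchange of one bromine with n-BuLi (1 equiv), trapping with B(OMe)3 and oxidation with H2O2/NaOH would give 5-bromo-2,6-dimethylnaphthalen-1-ol F10. Teuber oxidation with Fremy's salt, (KSO3)2NO, would give the para-quinone and return the route at 3.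

Further compounds
F1 | step 12 | [(3R,4S,5S,9R,10R-configured as 19)-4-[(tert-butyldimethylsilyl)oxymethyl]-3-hydroxy-4,10-dimethyl-8-methylidenedecalin-9-yl]methyl acetate | C=C1CC[C@H]2[C@@](C)(CC[C@@H](O)[C@]2(C)CO[Si](C)(C)C(C)(C)C)[C@@H]1COC(C)=O
F2 | step 12 | 4-[(tert-butyldimethylsilyl)oxymethyl]-9-(hydroxymethyl)-4,10-dimethyl-8-methylidenedecalin-3-ol, configured as 19 | C=C1CC[C@H]2[C@@](C)(CC[C@@H](O)[C@]2(C)CO[Si](C)(C)C(C)(C)C)[C@@H]1CO
F3 | step 12 | 4-[(tert-butyldimethylsilyl)oxymethyl]-3-hydroxy-4,10-dimethyl-8-methylidenedecalin-9-carbaldehyde, configured as 19 | C=C1CC[C@H]2[C@@](C)(CC[C@@H](O)[C@]2(C)CO[Si](C)(C)C(C)(C)C)[C@@H]1C=O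
F4 | step 12 | 11-hydroxy derivative of 19 (benzylic diol, both C11 epimers) | C=C1CC[C@H]2[C@@](C)(CC[C@@H](O)[C@]2(C)CO[Si](C)(C)C(C)(C)C)[C@@H]1C(O)c1c(C)ccc2c(OC)c(C)c(OC)c(OC)c12
F5 | step 12 | 3,11-bis(S-methyl xanthate) of F4 | C=C1CC[C@H]2[C@@](C)(CC[C@@H](OC(=S)SC)[C@]2(C)CO[Si](C)(C)C(C)(C)C)[C@@H]1C(OC(=S)SC)c1c(C)ccc2c(OC)c(C)c(OC)c(OC)c12
F6 | step 11 | 8-[(2E,6E)-farnesyl]-1,2,4-trimethoxy-3,7-dimethylnaphthalene | COc1c(OC)c(C)c(OC)c2ccc(C)c(C/C=C(C)/CC/C=C(C)/CCC=C(C)C)c12
F7 | step 11 | (2E,6E,10E)-2,6,10-trimethyl-12-(1,2,4-trimethoxy-3,7-dimethylnaphthalen-8-yl)dodeca-2,6,10-trien-1-ol | COc1c(OC)c(C)c(OC)c2ccc(C)c(C/C=C(C)/CC/C=C(C)/CC/C=C(C)/CO)c12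
F8 | step 11 | [(2R,3R)-2-methyl-3-[(3E,7E)-3,7-dimethyl-9-(1,2,4-trimethoxy-3,7-dimethylnaphthalen-8-yl)nona-3,7-dien-1-yl]oxiran-2-yl]methanol | COc1c(OC)c(C)c(OC)c2ccc(C)c(C/C=C(C)/CC/C=C(C)/CC[C@H]3O[C@]3(C)CO)c12
F9 | step 2 | 1,5-dibromo-2,6-dimethylnaphthalene | Cc1ccc2c(Br)c(C)ccc2c1Br
F10 | step 2 | 5-bromo-2,6-dimethylnaphthalen-1-ol | Cc1ccc2c(Br)c(C)ccc2c1O
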